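**Retrosynthetic overview**

1. The target comes from its tris(silyl ether) by buffered fluoride. Its only stereocentre, C2, is set one step earlier by ligand-controlled CuH 1,4-reduction of the C2=C3 bond of the corresponding flavone.
2. The plan rests on ring B, a benzene whose four adjacent carbons C1' (bond to C2 of ring C), C2' (geranyl), C3' (O) and C4' (O) all carry substituents. Instead of forcing geranyl into the hindered position of a catechol, ring B is built by [4+2] cycloaddition (bonds C1'–C2' and C5'–C6') of a geranyl-bearing 2,3-bis(silyloxy)-1,3-diene (C2' to C5') with a 2-ethynylchromone (C1', C6'), then dehydrogenation.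
3. The diene comes from 7,11-dimethyldodeca-6,10-diene-2,3-dione by double silyl enol ether formation; the dione comes from geranyl bromide and the enolate of biacetyl mono(dimethyl ketal).
4. The 2-ethynylchromone comes from the 2-carbaldehyde by one-carbon homologation, and the aldehyde from the chromone-2-carboxylate made from 2,4-dihydroxyacetophenone and diethyl oxalate.
5. Ring order: ring A is bought, ring C is closed by Claisen condensation and cyclodehydration, ring B is formed last by Diels–Alder reaction and aromatisation.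

Key step: step 9

**Remarks**

- Geranyl = (2E)-3,7-dimethylocta-2,6-dien-1-yl; TBS = tert-butyldimethylsilyl; TIPS = triisopropylsilyl.
- The diene carries TBS rather than trimethylsilyl ethers, so that the catechol ethers survive DDQH2, chromatography and the reduction without a silyl exchange.
- O7 carries TIPS, so that it survives borohydride in ethanol.
- Assumption: (S)-DTBM-SEGPHOS is taken to direct hydride to the Re face of C2 (giving 2S); if the sense proves opposite, the (R)-ligand is used with no other change.

**Route**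

Step 1
Reactants: 1 3,3-dimethoxybutan-2-one; 2 geranyl bromide ((2E)-1-bromo-3,7-dimethylocta-2,6-diene)
Product: 4 (6E)-2,2-dimethoxy-7,11-dimethyldodeca-6,10-dien-3-one, via lithium enolate 3 (not isolated)
Conditions: 1 (1.3 equiv), LiN(iPr)2 (1.3 equiv), THF, −78 °C; then 2 (1.0 equiv), DMPU, −78 to −20 °C
Reagents that add atoms: none
Why: Enolate alkylation, in which the ketone can be deprotonated only at its acetyl methyl (the other α-carbon is the quaternary ketal carbon) and the lithium enolate, kept in excess to suppress dialkylation, displaces the primary allylic bromide by SN2 with the (E)-olefin untouched.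

Step 2
Reactants: 4 (6E)-2,2-dimethoxy-7,11-dimethyldodeca-6,10-dien-3-one
Product: 5 (6E)-7,11-dimethyldodeca-6,10-diene-2,3-dione
Conditions: 2 M aq. HCl, THF, rt
Reagents that add atoms: water, O
Why: Acid-catalysed hydrolysis of a dimethyl ketal, run in dilute aqueous acid at room temperature where the isolated trisubstituted olefins of the geranyl chain should not be protonated.

Step 3
Reactants: 5 (6E)-7,11-dimethyldodeca-6,10-diene-2,3-dione
Product: 6 (3Z,6E)-2,3-bis(tert-butyldimethylsilyloxy)-7,11-dimethyldodeca-1,3,6,10-tetraene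
Conditions: TBSOTf (2.4 equiv), Et3N (5 equiv), CH2Cl2, −78 to 0 °C; purification on Et3N-deactivated silica
Reagents that add atoms: tert-butyldimethylsilyl trifluoromethanesulfonate (TBSOTf), CC(C)(C)[Si](C)(C)OS(=O)(=O)C(F)(F)F
Why: Double soft enolisation of a 1,2-dione with a silyl triflate and amine, in which only C1 and C4 offer α-protons so one constitution results, and the C3=C4 enol ether should form mainly as the (Z)-isomer (chain cis to oxygen, avoiding allylic strain with the C2 substituent), the geometry that can reach the s-cis diene conformation.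

Step 4
Reactants: 7 2,4-dihydroxyacetophenone; 8 diethyl oxalate
Product: 10 ethyl 7-hydroxy-4-oxo-4H-chromene-2-carboxylate, via diketo ester 9 (not isolated)
Conditions: NaOEt (4 equiv), EtOH, reflux; then conc. HCl, EtOH, reflux
Reagents that add atoms: none
Why: Crossed Claisen condensation of the acetophenone enolate with the non-enolisable oxalate gives the diketo ester, and acid then closes ring C by attack of the 2-hydroxyl on the α-keto carbonyl and dehydration (classical chromone-2-carboxylate synthesis).

Step 5
Reactants: 10 ethyl 7-hydroxy-4-oxo-4H-chromene-2-carboxylate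
Product: 11 ethyl 4-oxo-7-(triisopropylsilyloxy)-4H-chromene-2-carboxylate
Conditions: TIPSCl (1.2 equiv), imidazole (2.5 equiv), DMF, rt
Reagents that add atoms: triisopropylsilyl chloride (TIPSCl), CC(C)[Si](Cl)(C(C)C)C(C)C
Why: Standard silylation of an acidic phenol, giving an aryl silyl ether bulky enough to survive the borohydride step and removable by fluoride at the end.

Step 6
Reactants: 11 ethyl 4-oxo-7-(triisopropylsilyloxy)-4H-chromene-2-carboxylate
Product: 12 2-(hydroxymethyl)-7-(triisopropylsilyloxy)-4H-chromen-4-one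
Conditions: NaBH4 (2 equiv), THF/EtOH, 0 °C
Reagents that add atoms: none
Why: Chemoselective borohydride reduction of a chromone-2-carboxylate, whose ester is activated by the electron-poor C2 of the pyranone, while the vinylogous ester carbonyl C4 is too electron-rich to be reduced at 0 °C.

Step 7
Reactants: 12 2-(hydroxymethyl)-7-(triisopropylsilyloxy)-4H-chromen-4-one
Product: 13 4-oxo-7-(triisopropylsilyloxy)-4H-chromene-2-carbaldehyde
Conditions: Dess–Martin periodinane (1.2 equiv), CH2Cl2, 0 °C to rt; used crude
Reagents that add atoms: none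
Why: Dess–Martin oxidation takes the primary alcohol to the aldehyde under neutral, non-aqueous conditions without over-oxidation or loss of the silyl ether.

Step 8
Reactants: 13 4-oxo-7-(triisopropylsilyloxy)-4H-chromene-2-carbaldehyde
Product: 14 2-ethynyl-7-(triisopropylsilyloxy)-4H-chromen-4-one
Conditions: Me3SiCHN2 (1.1 equiv), LiN(iPr)2 (1.1 equiv), THF, −78 °C; then 13, −78 to 0 °C
Reagents that add atoms: trimethylsilyldiazomethane, C[Si](C)(C)C=[N+]=[N-]
Why: Colvin rearrangement (Seyferth–Gilbert-type homologation), in which lithiated trimethylsilyldiazomethane adds to the aldehyde, Peterson elimination and loss of N2 give an alkylidene carbene, and a 1,2-hydrogen shift gives the terminal alkyne under aprotic low-temperature conditions that spare the aryl silyl ether and the pyranone.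

Step 9
Reactants: 6 (3Z,6E)-2,3-bis(tert-butyldimethylsilyloxy)-7,11-dimethyldodeca-1,3,6,10-tetraene; 14 2-ethynyl-7-(triisopropylsilyloxy)-4H-chromen-4-one
Product: 16 2-[3,4-bis(tert-butyldimethylsilyloxy)-2-geranylphenyl]-7-(triisopropylsilyloxy)-4H-chromen-4-one, via cyclohexadiene cycloadduct 15 (not isolated)
Conditions: 6 (1.3 equiv), 14, BHT (cat.), toluene (1 M), sealed tube, 130 °C; then DDQ (1.2 equiv, in portions), 0 °C to rt, same flask
Reagents that add atoms: none
Why: The electron-rich diene 6 and the alkyne of 14, whose LUMO is lowered by conjugation through C2=C3 to the C4 carbonyl (a vinylogous ynone), should combine in a concerted, asynchronous, suprafacial [4+2] cycloaddition, the reaction type established for 2,3-bis(silyloxy)butadienes with acceptor alkynes followed by quinone dehydrogenation. Ring B is closed by this intermolecular cycloaddition, with C5'–C6' (diene CH2 to alkyne CH) as the leading bond and C1'–C2' (geranyl-bearing diene carbon to chromonyl-bearing alkyne carbon) as the lagging bond, giving the 1,4-cyclohexadiene 15. The selectivity needed is the ortho regiochemistry: the two silyloxy groups offset each other, so the 1-alkyl group leaves the larger HOMO coefficient on the unsubstituted diene terminus, which pairs with the alkyne terminus that has the larger LUMO coefficient and is also the less hindered carbon, the steric cost of placing geranyl next to the chromone falling on the late bond. The alkyne is preferred over the chromone C2=C3 bond because that bond is trisubstituted and deactivated by the ring oxygen, and any (3E)-diene cannot reach the s-cis conformation and stays out of the reaction. The only new stereocentre, the sp3 C2' of 15, is uncontrolled and is erased when DDQ abstracts hydride from a doubly allylic ring C–H and the cation loses a proton to give the benzene ring. The TBS ethers are expected to survive DDQH2 and chromatography.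

Step 10
Reactants: 16 2-[3,4-bis(tert-butyldimethylsilyloxy)-2-geranylphenyl]-7-(triisopropylsilyloxy)-4H-chromen-4-one
Product: 18 (2S)-2-[3,4-bis(tert-butyldimethylsilyloxy)-2-geranylphenyl]-7-(triisopropylsilyloxy)-2,3-dihydro-4H-chromen-4-one, via silyl enol ether 17 (not isolated)
Conditions: Cu(OAc)2·H2O (5 mol%), (S)-DTBM-SEGPHOS (5.5 mol%), (EtO)2MeSiH (1.5 equiv), toluene, 0 °C to rt; then 1 M aq. HCl, THF, 0 °C
Reagents that add atoms: none
Why: Asymmetric CuH conjugate reduction of a chromone, in which the bisphosphine-ligated CuH delivers hydride to the Re face of C2 under ligand control to set (2S), the copper enolate is trapped by the silane as enol ether 17 (which shields the ketone from 1,2-reduction and the C2–O1 bond from β-elimination), and brief acid hydrolysis frees the ketone without touching C2.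

Step 11
Reactants: 18 (2S)-2-[3,4-bis(tert-butyldimethylsilyloxy)-2-geranylphenyl]-7-(triisopropylsilyloxy)-2,3-dihydro-4H-chromen-4-one
Product: 19 (2S)-2-[2-geranyl-3,4-dihydroxyphenyl]-7-hydroxy-2,3-dihydro-4H-chromen-4-one (target)
Conditions: TBAF (4 equiv), AcOH (4 equiv), THF, 0 °C, Ar
Reagents that add atoms: none
Why: Fluoride cleavage of the three aryl silyl ethers, buffered with acetic acid so that the medium is never basic enough to open the flavanone to its chalcone (which would racemise C2) or to oxidise the catechol, and never acidic enough to cyclise the geranyl chain onto the 3'-hydroxyl.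

**Compound list**

1 | 3,3-dimethoxybutan-2-one (biacetyl mono(dimethyl ketal)) | CC(=O)C(C)(OC)OC | starting material
2 | geranyl bromide, (2E)-1-bromo-3,7-dimethylocta-2,6-diene | CC(C)=CCC/C(C)=C/CBr | starting material
3 | lithium 3,3-dimethoxybut-1-en-2-olate (lithium enolate of 1) | [Li]OC(=C)C(C)(OC)OC | intermediate
4 | (6E)-2,2-dimethoxy-7,11-dimethyldodeca-6,10-dien-3-one | CC(C)=CCC/C(C)=C/CCC(=O)C(C)(OC)OC | intermediate
5 | (6E)-7,11-dimethyldodeca-6,10-diene-2,3-dione | CC(C)=CCC/C(C)=C/CCC(=O)C(C)=O | intermediate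
6 | (3Z,6E)-2,3-bis(tert-butyldimethylsilyloxy)-7,11-dimethyldodeca-1,3,6,10-tetraene | CC(C)=CCC/C(C)=C/C/C=C(/C(=C)O[Si](C)(C)C(C)(C)C)O[Si](C)(C)C(C)(C)C | intermediate
7 | 2,4-dihydroxyacetophenone | CC(=O)c1ccc(O)cc1O | starting material
8 | diethyl oxalate | CCOC(=O)C(=O)OCC | starting material
9 | ethyl 4-(2,4-dihydroxyphenyl)-2,4-dioxobutanoate | CCOC(=O)C(=O)CC(=O)c1ccc(O)cc1O | intermediate
10 | ethyl 7-hydroxy-4-oxo-4H-chromene-2-carboxylate | CCOC(=O)c1cc(=O)c2ccc(O)cc2o1 | intermediate
11 | ethyl 4-oxo-7-(triisopropylsilyloxy)-4H-chromene-2-carboxylate | CCOC(=O)c1cc(=O)c2ccc(O[Si](C(C)C)(C(C)C)C(C)C)cc2o1 | intermediate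
12 | 2-(hydroxymethyl)-7-(triisopropylsilyloxy)-4H-chromen-4-one | OCc1cc(=O)c2ccc(O[Si](C(C)C)(C(C)C)C(C)C)cc2o1 | intermediate
13 | 4-oxo-7-(triisopropylsilyloxy)-4H-chromene-2-carbaldehyde | O=Cc1cc(=O)c2ccc(O[Si](C(C)C)(C(C)C)C(C)C)cc2o1 | intermediate
14 | 2-ethynyl-7-(triisopropylsilyloxy)-4H-chromen-4-one | C#Cc1cc(=O)c2ccc(O[Si](C(C)C)(C(C)C)C(C)C)cc2o1 | intermediate
15 | 2-[4,5-bis(tert-butyldimethylsilyloxy)-6-geranylcyclohexa-1,4-dien-1-yl]-7-(triisopropylsilyloxy)-4H-chromen-4-one (racemic at ring carbon 6) | CC(C)=CCC/C(C)=C/CC1C(c2cc(=O)c3ccc(O[Si](C(C)C)(C(C)C)C(C)C)cc3o2)=CCC(O[Si](C)(C)C(C)(C)C)=C1O[Si](C)(C)C(C)(C)C | intermediate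
16 | 2-[3,4-bis(tert-butyldimethylsilyloxy)-2-geranylphenyl]-7-(triisopropylsilyloxy)-4H-chromen-4-one | CC(C)=CCC/C(C)=C/Cc1c(-c2cc(=O)c3ccc(O[Si](C(C)C)(C(C)C)C(C)C)cc3o2)ccc(O[Si](C)(C)C(C)(C)C)c1O[Si](C)(C)C(C)(C)C | intermediate
17 | (2S)-2-[3,4-bis(tert-butyldimethylsilyloxy)-2-geranylphenyl]-4-[diethoxy(methyl)silyloxy]-7-(triisopropylsilyloxy)-2H-chromene | CC(C)=CCC/C(C)=C/Cc1c([C@@H]2C=C(O[Si](C)(OCC)OCC)c3ccc(O[Si](C(C)C)(C(C)C)C(C)C)cc3O2)ccc(O[Si](C)(C)C(C)(C)C)c1O[Si](C)(C)C(C)(C)C | intermediate
18 | (2S)-2-[3,4-bis(tert-butyldimethylsilyloxy)-2-geranylphenyl]-7-(triisopropylsilyloxy)-2,3-dihydro-4H-chromen-4-one | CC(C)=CCC/C(C)=C/Cc1c([C@@H]2CC(=O)c3ccc(O[Si](C(C)C)(C(C)C)C(C)C)cc3O2)ccc(O[Si](C)(C)C(C)(C)C)c1O[Si](C)(C)C(C)(C)C | intermediate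
19 | (2S)-2-{2-[(2E)-3,7-dimethylocta-2,6-dien-1-yl]-3,4-dihydroxyphenyl}-7-hydroxy-2,3-dihydro-4H-chromen-4-one | CC(C)=CCC/C(C)=C/Cc1c([C@@H]2CC(=O)c3ccc(O)cc3O2)ccc(O)c1O | target

**Step count**

Total: 11 steps. Longest linear sequence: 8 steps (steps 4 to 11); the diene branch (steps 1 to 3) joins at step 9.

**Steps most likely to fail**

1. Step 9. The cycloaddition to the only moderately activated alkyne may be slower than thermal decay of the silyloxydiene or oligomerisation of the alkyne. The ortho preference may also erode at the temperature needed, and DDQ may begin to abstract hydride from the benzylic–allylic CH2 of the product.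
Fallback, setting out from diene 6 and acetophenone 7 and returning at flavone 16: 6 is heated with methyl propiolate (toluene, 80 °C), a far stronger terminal acceptor alkyne that reacts at lower temperature in the same ortho sense, to give methyl 4,5-bis(tert-butyldimethylsilyloxy)-6-geranylcyclohexa-1,4-diene-1-carboxylate F1. DDQ then dehydrogenates this to methyl 3,4-bis(tert-butyldimethylsilyloxy)-2-geranylbenzoate F2. Separately, 7 is silylated at its non-chelated 4-hydroxyl (TIPSCl, imidazole, CH2Cl2) to 1-[2-hydroxy-4-(triisopropylsilyloxy)phenyl]ethanone F3. Its dianion (LiN(SiMe3)2, 3 equiv, THF, −78 °C to rt) undergoes Claisen condensation with F2 to give 1-[3,4-bis(tert-butyldimethylsilyloxy)-2-geranylphenyl]-3-[2-hydroxy-4-(triisopropylsilyloxy)phenyl]propane-1,3-dione F4. Cyclodehydration (cat. TsOH·H2O, toluene, 60 °C) then closes ring C to give 16.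

2. Step 10. Hydride transfer to the hindered C2, which carries a twisted ortho-substituted aryl group and a donor oxygen, may be slow. Facial discrimination may be poor, or 1,2-reduction and β-elimination of the aryloxide may compete.
Fallback, setting out from flavone 16 and returning at flavanone 18: 1,4-reduction with LiBH(sBu)3 (THF, −78 °C, cold AcOH quench) gives racemic 2-[3,4-bis(tert-butyldimethylsilyloxy)-2-geranylphenyl]-7-(triisopropylsilyloxy)-2,3-dihydro-4H-chromen-4-one F5. Kinetic resolution by asymmetric transfer hydrogenation (RuCl(p-cymene)[(R,R)-TsDPEN] or its antipode, whichever consumes the (2R)-ketone faster, HCO2H/Et3N, EtOAc, rt, to about half conversion) reduces the (2R)-ketone to (2R,4R)-2-[3,4-bis(tert-butyldimethylsilyloxy)-2-geranylphenyl]-7-(triisopropylsilyloxy)-3,4-dihydro-2H-chromen-4-ol F6. The unreacted (2S)-ketone 18 is separated by chromatography.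

3. Step 8. The diazo carbanion may add to the pyranone or to the newly formed acceptor alkyne (pyrazole formation) instead of stopping at homologation of the aldehyde, or the aryl silyl ether may be lost to the lithium base.
Fallback, setting out from aldehyde 13 and returning at alkyne 14: base-free dibromo-olefination (CBr4, PPh3, CH2Cl2, 0 °C) gives 2-(2,2-dibromovinyl)-7-(triisopropylsilyloxy)-4H-chromen-4-one F7. Hydrogenolysis with Bu3SnH and catalytic Pd(PPh3)4 (toluene, rt) removes the bromine trans to the chromone to give 2-[(Z)-2-bromovinyl]-7-(triisopropylsilyloxy)-4H-chromen-4-one F8. Anti elimination of HBr with DBU (MeCN, 60 °C) then gives 14.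

**Further compounds**

F1 | step 9 | methyl 4,5-bis(tert-butyldimethylsilyloxy)-6-geranylcyclohexa-1,4-diene-1-carboxylate | CC(C)=CCC/C(C)=C/CC1C(C(=O)OC)=CCC(O[Si](C)(C)C(C)(C)C)=C1O[Si](C)(C)C(C)(C)C
F2 | step 9 | methyl 3,4-bis(tert-butyldimethylsilyloxy)-2-geranylbenzoate | CC(C)=CCC/C(C)=C/Cc1c(C(=O)OC)ccc(O[Si](C)(C)C(C)(C)C)c1O[Si](C)(C)C(C)(C)C
F3 | step 9 | 1-[2-hydroxy-4-(triisopropylsilyloxy)phenyl]ethanone | CC(=O)c1ccc(O[Si](C(C)C)(C(C)C)C(C)C)cc1O
F4 | step 9 | 1-[3,4-bis(tert-butyldimethylsilyloxy)-2-geranylphenyl]-3-[2-hydroxy-4-(triisopropylsilyloxy)phenyl]propane-1,3-dione | CC(C)=CCC/C(C)=C/Cc1c(C(=O)CC(=O)c2ccc(O[Si](C(C)C)(C(C)C)C(C)C)cc2O)ccc(O[Si](C)(C)C(C)(C)C)c1O[Si](C)(C)C(C)(C)C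
F5 | step 10 | racemic 2-[3,4-bis(tert-butyldimethylsilyloxy)-2-geranylphenyl]-7-(triisopropylsilyloxy)-2,3-dihydro-4H-chromen-4-one | CC(C)=CCC/C(C)=C/Cc1c(C2CC(=O)c3ccc(O[Si](C(C)C)(C(C)C)C(C)C)cc3O2)ccc(O[Si](C)(C)C(C)(C)C)c1O[Si](C)(C)C(C)(C)C
F6 | step 10 | (2R,4R)-2-[3,4-bis(tert-butyldimethylsilyloxy)-2-geranylphenyl]-7-(triisopropylsilyloxy)-3,4-dihydro-2H-chromen-4-ol | CC(C)=CCC/C(C)=C/Cc1c([C@H]2C[C@@H](O)c3ccc(O[Si](C(C)C)(C(C)C)C(C)C)cc3O2)ccc(O[Si](C)(C)C(C)(C)C)c1O[Si](C)(C)C(C)(C)C
F7 | step 8 | 2-(2,2-dibromovinyl)-7-(triisopropylsilyloxy)-4H-chromen-4-one | BrC(Br)=Cc1cc(=O)c2ccc(O[Si](C(C)C)(C(C)C)C(C)C)cc2o1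
F8 | step 8 | 2-[(Z)-2-bromovinyl]-7-(triisopropylsilyloxy)-4H-chromen-4-one | Br/C=C\c1cc(=O)c2ccc(O[Si](C(C)C)(C(C)C)C(C)C)cc2o1
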